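At the start of this flask the starting material goes to side product at 2040 mM h⁻¹, far faster than gas transfer can feed the target-forming step, at 118 mM h⁻¹ at most.

    gas phase ⇌ dissolved gas, rate k1*(csat - [dissolved gas]) (k1 = 3.2 h⁻¹, csat = 37 mM)
    starting material + dissolved gas → target (k2 = 94 M⁻¹ h⁻¹)
    starting material → side product (k3 = 5.1 h⁻¹)
    crystals ⇌ target, rate k4*(cs4 - [target]) while solid is left; crystals form when [target] > cs4 (cs4 = 7.6 mM, k4 = 1.8 h⁻¹)
    dissolved gas + target → over-reaction product (k5 = 1.2 M⁻¹ h⁻¹)

starting material 0.40 M; gas phase 37 mM (held); time 2.5 d

- for target the crystals are counted in
- as a solid, counted per litre of solution: crystals
- at the start none of the gas is dissolved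
- run time (flask): 2.5 d

- how much target and crystals together there is at 2.5 d, in percent of the starting material charged
- the change that raises the amount of target and crystals together at 2.5 d, in percent of the starting material charged most ("none" if none brings more than 2 percentage points) (Wednesday's / Sunday's / Friday's / Thursday's / none)
- amount of target and crystals together at 2.5 d, in percent of the starting material charged, after Wednesday's

- Wednesday's: doubling the solubility in step 4, all else as stated
- Sunday's: doubling the dissolution coefficient of step 4, all else as stated
- Friday's: doubling the saturation concentration of gas phase, all else as stated
- Thursday's: doubling the transfer coefficient of step 1, all else as stated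

So we reckon with two amounts: the stock of target laid down early, and what the over-reaction takes from it by 2.5 d. We take [dissolved gas] at the level where transfer balances capture by the target-forming step, and let each portion of starting material go to target in the share which that step takes of its own rate plus that of the side reaction; summed over the charge, this estimate puts the stock at 48.2 mM, more than the solution holds. The excess stands as crystals, which redissolve far faster than the over-reaction consumes target, so [target] stays near 7.6 mM; gas transfer likewise outruns the gas use, so [dissolved gas] stays near 37 mM. With both concentrations held, the loss is zero-order in the stock: the crystal-era drain, the product of k5, saturation gas and solubility, is 0.337 mM h⁻¹. Over the run it takes 20.2 mM, and the stock is 2.39 times that, so we expect 7.00%. Wednesday's doubles the drain, giving 1.94%. Sunday's leaves the drain alone; Thursday's and Friday's both double the feed, but Friday's also doubles the drain, so we choose Thursday's.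

The forecast gave 5.8%, Thursday's and 1.7% after Wednesday's, holding that “dissolved target held near its solubility is steadily eaten by near-saturated gas”.

The flask gives 4.31%, below our 7.00%, with Thursday's best at 4.9 percentage points and 1.19% after Wednesday's. Dissolved target reads 97.6% of saturation at 1.25 d. The crystals left at 2.50 d, 2.46% of the charge, are 9.84 mM, which the drain of 0.337 mM h⁻¹ clears in 29.2 h. The same flask read later, at 6.0 d, holds crystals at 0% and target and crystals together at 0.169%.

The numbers are assumed; the flask was simulated.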